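## Retrosynthetic overview

1. Irisoquin (quinone numbering: C1=O, C2–OH, C3–octadecyl, C4=O, C5–OMe, C6–H) is traced back, by removal of the C5 O-methyl group, to 2,5-dihydroxy-3-octadecyl-1,4-benzoquinone.
2. The quinone ring, the only ring, is cut at C3–C4 and at C5–C6. A [4+2] double Claisen annulation joins docosane-2,3-dione (C6–C1–C2–C3 with the side chain) to dimethyl oxalate (C4–C5) and gives the ring directly at the quinone oxidation level.
3. Enabling feature: the 1,2,4,5-tetraoxygenated six-membered ring is an enol form of a cyclohexane-1,2,4,5-tetraone. C3 and C6 each lie between two carbonyl carbons, so C3–C4 and C5–C6 are both 1,3-dicarbonyl (Claisen) bonds and C4–C5 is an oxalyl unit.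
4. The diketone comes from icosanoic acid through its Weinreb amide and 1-ethoxyvinyllithium as an acetyl anion equivalent.

Key step: step 3

Assumption: a cyclohexane-1,2,4,5-tetraone carrying hydrogen at C3 and C6 is taken to exist entirely as its 2,5-dihydroxy-1,4-benzoquinone tautomer, so no separate oxidation step is planned.

## Route

Step 1
Reactants: 1 icosanoic acid; 2 N,O-dimethylhydroxylamine hydrochloride
Product: 4 N-methoxy-N-methylicosanamide, via 1-icosanoylimidazole 3 (not isolated)
Conditions: 1,1'-carbonyldiimidazole (1.2 equiv), THF, 40 °C; then 2 (1.5 equiv), rt
Reagents that add atoms: none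
Why: Activation of the acid as its N-acylimidazole followed by aminolysis is standard Weinreb amide formation, and the saturated chain carries nothing else that reacts.

Step 2
Reactants: 4 N-methoxy-N-methylicosanamide; 5 ethyl vinyl ether
Product: 8 docosane-2,3-dione, via 1-ethoxyvinyllithium 6 (not isolated), via 2-ethoxydocos-1-en-3-one 7 (not isolated)
Conditions: 5 (3 equiv), t-BuLi (2.5 equiv), THF, −78 to 0 °C; then 4 in THF, −40 °C to rt; then 2 M aq. HCl, THF, rt
Reagents that add atoms: water, O
Why: Acylation of the acetyl anion equivalent 1-ethoxyvinyllithium by a Weinreb amide stops at the ketone stage because of the stable lithium chelate (Weinreb ketone synthesis), and mild aqueous acid then hydrolyses the enol ether of the alpha-ethoxy enone to the 1,2-diketone.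

Step 3
Reactants: 8 docosane-2,3-dione; 9 dimethyl oxalate
Product: 12 2,5-dihydroxy-3-octadecyl-1,4-benzoquinone, via methyl 2,4,5-trioxotetracosanoate 10 (not isolated), via disodium 3-octadecyl-2,5-dioxido-1,4-benzoquinone 11 (not isolated)
Conditions: 9 (2 equiv), NaOMe (4 equiv), THF–MeOH, slow addition of 8 at 0 °C, then 60 °C; then 2 M aq. HCl, 0 °C
Reagents that add atoms: none
Why: Proposed new method: a crossed double Claisen annulation of an enolisable 1,2-diketone with an oxalate diester, reasoned as follows: methoxide reversibly forms the C1-methyl enolate of 8, which is C-acylated by the non-enolisable, highly electrophilic oxalate 9 to give 10 (held as its stabilised enolate), a second deprotonation at C6 of 10 lets that enolate attack the remaining ester carbonyl with loss of methoxide, and the cyclic tetraone is at once doubly deprotonated to the bis-vinylogous carboxylate 11, which pulls every preceding equilibrium forward and on acidification gives 12 without any oxidant. The closest known reaction types are the oxalate Claisen acylation of ketone enolates, the double oxalate Claisen annulation of dialkyl ketones to cyclopentane-1,2,4-triones, and the Fichter self-condensation of 2-oxoalkanoate esters to 3,6-dialkyl-2,5-dihydroxy-1,4-benzoquinones, which builds the same ring through the same kind of C–C bond. The single ring closes by a 6-(enolendo)-exo-trig Dieckmann-type acylation, whereas the competing aldol closure onto the C2 ketone of 10 would be a disfavoured 5-(enolendo)-exo-trig process. No stereocentre is formed. The step needs cross-condensation over self-aldol condensation of 8 and C-acylation over O-acylation: the first should be secured by slow addition of 8 to an excess of 9 and base and by the reversibility of the aldol pathway, the second by the reversibility of O-acylation under methoxide, since only the C,C-diacylated ring can fall into the dianion sink. Regiochemistry is not an issue, because 9 is symmetrical and either order of the two acylations converges on the same ring.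

Step 4
Reactants: 12 2,5-dihydroxy-3-octadecyl-1,4-benzoquinone
Product: 13 irisoquin (2-hydroxy-5-methoxy-3-octadecyl-1,4-benzoquinone)
Conditions: MeOH–CH2Cl2, H2SO4 (cat.), reflux, stopped at the monoether stage
Reagents that add atoms: methanol, CO
Why: Acid-catalysed addition–elimination of methanol at the vinylogous carboxylic acid (Fischer-type etherification of a hydroxyquinone) should take place at the C5 hydroxyl next to the unsubstituted C6–H, because the C2 hydroxyl is flanked by the octadecyl chain and its ether would be both slower to form and thermodynamically disfavoured under these reversible conditions.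

## Compound list

1 | icosanoic acid (arachidic acid) | CCCCCCCCCCCCCCCCCCCC(=O)O | starting material
2 | N,O-dimethylhydroxylamine hydrochloride | CNOC.Cl | starting material
3 | 1-icosanoylimidazole (formed in the flask) | CCCCCCCCCCCCCCCCCCCC(=O)n1ccnc1 | intermediate
4 | N-methoxy-N-methylicosanamide | CCCCCCCCCCCCCCCCCCCC(=O)N(C)OC | intermediate
5 | ethyl vinyl ether | C=COCC | starting material
6 | 1-ethoxyvinyllithium (formed in the flask) | [Li]C(=C)OCC | intermediate
7 | 2-ethoxydocos-1-en-3-one (formed in the flask) | CCCCCCCCCCCCCCCCCCCC(=O)C(=C)OCC | intermediate
8 | docosane-2,3-dione | CCCCCCCCCCCCCCCCCCCC(=O)C(C)=O | intermediate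
9 | dimethyl oxalate | COC(=O)C(=O)OC | starting material
10 | methyl 2,4,5-trioxotetracosanoate (formed in the flask) | CCCCCCCCCCCCCCCCCCCC(=O)C(=O)CC(=O)C(=O)OC | intermediate
11 | disodium 2-octadecyl-3,6-dioxocyclohexa-1,4-diene-1,4-diolate (formed in the flask) | CCCCCCCCCCCCCCCCCCC1=C([O-])C(=O)C=C([O-])C1=O.[Na+].[Na+] | intermediate
12 | 2,5-dihydroxy-3-octadecylcyclohexa-2,5-diene-1,4-dione | CCCCCCCCCCCCCCCCCCC1=C(O)C(=O)C=C(O)C1=O | intermediate
13 | irisoquin, 2-hydroxy-5-methoxy-3-octadecylcyclohexa-2,5-diene-1,4-dione | CCCCCCCCCCCCCCCCCCC1=C(O)C(=O)C=C(OC)C1=O | target

## Step count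

Total steps: 4. Longest linear sequence: 4 steps (1 → 4 → 8 → 12 → 13).

## Steps most likely to fail

**Step 3 (proposed new method).** Base-mediated self-aldol condensation of the diketone may outrun its cross-acylation, or the mono-acylated intermediate may be diverted by retro-Claisen cleavage or O-cyclisation before the ring closes. The fallback uses known reactions in a stepwise order and keeps the 1,2-diketone masked until the first C–C bond is in place. It sets out from 7, which is isolated from step 2 by a buffered NH4Cl work-up in place of the HCl treatment. Kinetic deprotonation of 7 at C4, its only enolisable position, with LiN(SiMe3)2 (THF, −78 °C) and Claisen acylation with 9 should give methyl 3-(2-ethoxyprop-2-enoyl)-2-oxohenicosanoate F1. Mild aqueous HCl in THF should then hydrolyse the enol ether to methyl 3-octadecyl-2,4,5-trioxohexanoate F2. NaOMe in THF–MeOH should close the ring by Dieckmann-type acylation of the methyl ketone enolate onto the ester, and acidification brings the sequence back to the route at 12.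

**Step 4.** Etherification may stall because of poor solubility of the long-chain quinone, or lose site selectivity and run on to double methylation when forced. The fallback sets out from 12. Exhaustive O-methylation with Me2SO4 and K2CO3 in acetone should give 2,5-dimethoxy-3-octadecyl-1,4-benzoquinone F3. Selective acid hydrolysis (aqueous HClO4, 1,4-dioxane, rt) should then remove the C2 methoxy group, which is twisted out of conjugation by the neighbouring octadecyl chain and is the more labile vinylogous ester. This comes back to the route at 13.

**Step 2.** Acyl transfer may be incomplete if the long-chain amide precipitates at low temperature, the amide may be deprotonated at its alpha carbon instead, or the diketone may self-condense under the acid used for enol ether hydrolysis. The fallback sets out from 4 and uses a different acyl anion equivalent with non-hydrolytic unmasking. Acylation of 2-lithio-2-methyl-1,3-dithiane (from 2-methyl-1,3-dithiane and n-BuLi, THF, −30 to 0 °C) by 4 should give 1-(2-methyl-1,3-dithian-2-yl)icosan-1-one F4. Oxidative dethioketalisation with PhI(OCOCF3)2 in NaHCO3-buffered aqueous MeCN at rt should then release the diketone, which returns to the route at 8.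

## Further compounds

F1 | step 3 | methyl 3-(2-ethoxyprop-2-enoyl)-2-oxohenicosanoate | CCCCCCCCCCCCCCCCCCC(C(=O)C(=O)OC)C(=O)C(=C)OCC
F2 | step 3 | methyl 3-octadecyl-2,4,5-trioxohexanoate | CCCCCCCCCCCCCCCCCCC(C(=O)C(=O)OC)C(=O)C(C)=O
F3 | step 4 | 2,5-dimethoxy-3-octadecylcyclohexa-2,5-diene-1,4-dione | CCCCCCCCCCCCCCCCCCC1=C(OC)C(=O)C=C(OC)C1=O
F4 | step 2 | 1-(2-methyl-1,3-dithian-2-yl)icosan-1-one | CCCCCCCCCCCCCCCCCCCC(=O)C1(C)SCCCS1
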